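**Plan**

- Cuts, in retrosynthetic order: the two quinone C=O groups (back to aryl methyl ethers), two ring hydrogens (furan back to 2,5-dihydrofuran), the furan C3–C4 bond (ring-closing metathesis), the O1–C5 ether bond, the prenyl C=C (cross-metathesis), the ester C–O bond, and the carbinol C–CH2 bond (allylation).
- Enabling feature: numbering the furan from oxygen with the quinone-bearing carbon as C2, the C3–C4 bond joins the unsubstituted C3–H to C4, which carries the stereogenic acyloxy chain. It therefore unfolds into a vinyl group on C2 and a 1,1-disubstituted alkene attached to C5, tied together through O1.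
- Forward: the side-chain fragment is built from 2-methylidenepropane-1,3-diol (allylation, acylation, cross-metathesis, bromide) and joined through oxygen to an aryl vinyl carbinol; the five-membered ring is then closed and aromatised, and the benzoquinone is unveiled last.
- Stereochemistry: the single (R) centre comes from a Brown allylboration with the (−)-α-pinene-derived borane and is not touched again. The benzylic centre of the ether is carried as both epimers and disappears on aromatisation.

Key step: step 10

Assumption: compounds 16 and 17 are used as mixtures of the two epimers at the aryl-bearing carbon, which is acceptable because that carbon becomes furan C2 in step 11.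

**Route**

Step 1
Reactants: 1 2-methylidenepropane-1,3-diol
Product: 3 2-({[tert-butyl(dimethyl)silyl]oxy}methyl)prop-2-en-1-ol, via monosodium alkoxide 2 (not isolated)
Conditions: NaH (1 equiv), THF, 0 °C to rt; then TBSCl (1 equiv)
Reagents that add atoms: tert-butyl(chloro)dimethylsilane (TBSCl), CC(C)(C)[Si](C)(C)Cl
Why: Monosilylation of a symmetrical diol by O-silylation of its sparingly soluble monosodium alkoxide, which reacts with the silyl chloride faster than it equilibrates to the dialkoxide, so only one hydroxyl should be capped.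

Step 2
Reactants: 3 2-({[tert-butyl(dimethyl)silyl]oxy}methyl)prop-2-en-1-ol
Product: 4 2-({[tert-butyl(dimethyl)silyl]oxy}methyl)prop-2-enal
Conditions: MnO2 (activated, excess), CH2Cl2, rt
Reagents that add atoms: none
Why: Allylic alcohol oxidation with activated MnO2 stops at the enal and leaves the silyl ether and the 1,1-disubstituted alkene alone.

Step 3
Reactants: 4 2-({[tert-butyl(dimethyl)silyl]oxy}methyl)prop-2-enal
Product: 6 (3R)-2-({[tert-butyl(dimethyl)silyl]oxy}methyl)hexa-1,5-dien-3-ol, via diisopinocampheylborinate ester 5 (not isolated)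
Conditions: (+)-Ipc2B(allyl) [from (−)-α-pinene], Et2O, −78 °C; then NaOH, H2O2, H2O, 0 °C to rt
Reagents that add atoms: (+)-B-allyldiisopinocampheylborane, C=CCB([C@H]1C[C@H]2C[C@@H]([C@@H]1C)C2(C)C)[C@H]1C[C@H]2C[C@@H]([C@@H]1C)C2(C)C
Why: Brown asymmetric allylboration through a closed chair-like six-membered transition state, in which the two isopinocampheyl groups of the (−)-α-pinene-derived borane steer the allyl group onto the Re face of the aldehyde and so set the (R)-carbinol (the 2-substituted vinyl group outranks allyl), after which alkaline H2O2 cleaves the borinate.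

Step 4
Reactants: 6 (3R)-2-({[tert-butyl(dimethyl)silyl]oxy}methyl)hexa-1,5-dien-3-ol; 7 3-methylbutanoyl chloride
Product: 8 (3R)-2-({[tert-butyl(dimethyl)silyl]oxy}methyl)hexa-1,5-dien-3-yl 3-methylbutanoate
Conditions: pyridine, DMAP (cat.), CH2Cl2, 0 °C to rt
Reagents that add atoms: none
Why: DMAP-catalysed acylation of a secondary allylic alcohol by an acid chloride (nucleophilic catalysis through the acylpyridinium ion) keeps the configuration because the C–O bond of the stereocentre is never broken.

Step 5
Reactants: 8 (3R)-2-({[tert-butyl(dimethyl)silyl]oxy}methyl)hexa-1,5-dien-3-yl 3-methylbutanoate; 9 2-methylbut-2-ene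
Product: 10 (3R)-2-({[tert-butyl(dimethyl)silyl]oxy}methyl)-6-methylhepta-1,5-dien-3-yl 3-methylbutanoate
Conditions: second-generation Grubbs catalyst RuCl2(=CHPh)(PCy3)(H2IMes) (5 mol %), 9 as co-solvent, CH2Cl2, 35 °C, sealed tube
Reagents that add atoms: none
Why: Olefin cross-metathesis in which the monosubstituted vinyl group exchanges its CH2 terminus for the isopropylidene unit of 2-methylbut-2-ene used in large excess, while the hindered 1,1-disubstituted alkene flanked by two allylic substituents is a poor partner and the two alkenes of 8 could only close a four-membered ring.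

Step 6
Reactants: 10 (3R)-2-({[tert-butyl(dimethyl)silyl]oxy}methyl)-6-methylhepta-1,5-dien-3-yl 3-methylbutanoate
Product: 11 (3R)-2-(hydroxymethyl)-6-methylhepta-1,5-dien-3-yl 3-methylbutanoate
Conditions: HF·pyridine, pyridine, THF, 0 °C to rt
Reagents that add atoms: none
Why: Fluoride-mediated Si–O cleavage under buffered, non-basic conditions frees the primary allylic alcohol without inviting base-promoted 1,3-migration of the neighbouring acyl group.

Step 7
Reactants: 11 (3R)-2-(hydroxymethyl)-6-methylhepta-1,5-dien-3-yl 3-methylbutanoate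
Product: 12 (3R)-2-(bromomethyl)-6-methylhepta-1,5-dien-3-yl 3-methylbutanoate
Conditions: CBr4, PPh3, CH2Cl2, 0 °C
Reagents that add atoms: tetrabromomethane, BrC(Br)(Br)Br
Why: Appel bromination through an alkoxyphosphonium salt converts the primary allylic alcohol to the bromide under neutral conditions that spare the ester and both alkenes, and direct or allylic displacement on the 2-substituted allyl unit gives the same bromide.

Step 8
Reactants: 13 2,5-dimethoxybenzaldehyde
Product: 15 racemic 1-(2,5-dimethoxyphenyl)prop-2-en-1-ol, via bromomagnesium alkoxide 14 (not isolated)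
Conditions: CH2=CHMgBr, THF, 0 °C; then aq NH4Cl
Reagents that add atoms: vinylmagnesium bromide, C=C[Mg]Br
Why: 1,2-Addition of a vinyl Grignard reagent to an aromatic aldehyde gives the secondary benzylic allylic alcohol, whose configuration is irrelevant because this carbon becomes furan C2.

Step 9
Reactants: 12 (3R)-2-(bromomethyl)-6-methylhepta-1,5-dien-3-yl 3-methylbutanoate; 15 racemic 1-(2,5-dimethoxyphenyl)prop-2-en-1-ol
Product: 16 (3R)-2-({[1-(2,5-dimethoxyphenyl)prop-2-en-1-yl]oxy}methyl)-6-methylhepta-1,5-dien-3-yl 3-methylbutanoate (both epimers at the benzylic carbon)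
Conditions: Ag2O, 15 (3 equiv), 4 Å molecular sieves, CH2Cl2, rt, dark
Reagents that add atoms: none
Why: Ag2O-promoted O-alkylation (a Williamson-type etherification under non-basic conditions), in which monovalent silver pulls bromide from the allylic bromide while the alcohol attacks either CH2 terminus of the 2-substituted allyl unit to give the same ether, so the isovalerate never meets an alkoxide.

Step 10
Reactants: 16 (3R)-2-({[1-(2,5-dimethoxyphenyl)prop-2-en-1-yl]oxy}methyl)-6-methylhepta-1,5-dien-3-yl 3-methylbutanoate
Product: 17 (1R)-1-[5-(2,5-dimethoxyphenyl)-2,5-dihydrofuran-3-yl]-4-methylpent-3-en-1-yl 3-methylbutanoate (both epimers at the aryl-bearing ring carbon)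
Conditions: second-generation Hoveyda–Grubbs catalyst RuCl2(=CH-C6H4-2-OiPr)(H2IMes) (5 mol %), CH2Cl2 (0.01 M), 40 °C
Reagents that add atoms: none
Why: Ring-closing olefin metathesis: the ruthenium alkylidene first exchanges onto the monosubstituted vinyl group and then adds across the tethered 1,1-disubstituted alkene to a ruthenacyclobutane, whose cycloreversion delivers the ring double bond (the future furan C3–C4 bond) and, after turnover, ethene. The closest known reaction type is the ring-closing metathesis of allyl 2-substituted-allyl ethers to 3-substituted 2,5-dihydrofurans with second-generation ruthenium catalysts. The one ring formed, the five-membered oxacycle, is closed by C=C bond formation between the vinyl CH and the methylidene-bearing carbon, which are tethered by the three-atom C–O–C unit. No stereocentre is created; the acyloxy-bearing (R) centre is only a spectator next to the new alkene and the benzylic carbon remains a mixture of epimers. The step needs chemoselectivity among three alkenes, which is secured because the trisubstituted prenyl alkene is the slowest to engage and any ring it might form would be four-membered (with the methylidene carbon) or eight-membered (with the vinyl carbon), while high dilution suppresses intermolecular cross-metathesis.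

Step 11
Reactants: 17 (1R)-1-[5-(2,5-dimethoxyphenyl)-2,5-dihydrofuran-3-yl]-4-methylpent-3-en-1-yl 3-methylbutanoate
Product: 18 (1R)-1-[5-(2,5-dimethoxyphenyl)furan-3-yl]-4-methylpent-3-en-1-yl 3-methylbutanoate
Conditions: DDQ (1.1 equiv), benzene, rt
Reagents that add atoms: none
Why: DDQ dehydrogenation, in which hydride abstraction from the doubly activated ring C–H (benzylic, allylic and next to oxygen) gives an aryl-stabilised oxocarbenium ion that loses a proton from the ring CH2 to give the aromatic furan and thereby erases the benzylic stereocentre.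

Step 12
Reactants: 18 (1R)-1-[5-(2,5-dimethoxyphenyl)furan-3-yl]-4-methylpent-3-en-1-yl 3-methylbutanoate
Product: 19 (1R)-1-[5-(3,6-dioxocyclohexa-1,4-dien-1-yl)furan-3-yl]-4-methylpent-3-en-1-yl 3-methylbutanoate
Conditions: (NH4)2Ce(NO3)6 (2.5 equiv), MeCN/H2O, 0 °C
Reagents that add atoms: water, O
Why: Oxidative demethylation of a 1,4-dimethoxyarene by tetravalent cerium, in which two one-electron oxidations with addition of water at the methoxy-bearing carbons and loss of methanol give the 1,4-benzoquinone, a process that should be fast at 0 °C relative to attack on the furan, the trisubstituted alkene or the ester.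

**Compound list**

1 | 2-methylidenepropane-1,3-diol | C=C(CO)CO | starting material
2 | sodium 2-(hydroxymethyl)prop-2-en-1-olate | C=C(CO)C[O-].[Na+] | intermediate (not isolated)
3 | 2-({[tert-butyl(dimethyl)silyl]oxy}methyl)prop-2-en-1-ol | C=C(CO)CO[Si](C)(C)C(C)(C)C | intermediate
4 | 2-({[tert-butyl(dimethyl)silyl]oxy}methyl)prop-2-enal | C=C(C=O)CO[Si](C)(C)C(C)(C)C | intermediate
5 | (3R)-2-({[tert-butyl(dimethyl)silyl]oxy}methyl)hexa-1,5-dien-3-yl diisopinocampheylborinate (isopinocampheyl groups from (−)-α-pinene) | C=CC[C@@H](OB([C@H]1C[C@H]2C[C@@H]([C@@H]1C)C2(C)C)[C@H]1C[C@H]2C[C@@H]([C@@H]1C)C2(C)C)C(=C)CO[Si](C)(C)C(C)(C)C | intermediate (not isolated)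
6 | (3R)-2-({[tert-butyl(dimethyl)silyl]oxy}methyl)hexa-1,5-dien-3-ol | C=CC[C@@H](O)C(=C)CO[Si](C)(C)C(C)(C)C | intermediate
7 | 3-methylbutanoyl chloride | CC(C)CC(Cl)=O | starting material
8 | (3R)-2-({[tert-butyl(dimethyl)silyl]oxy}methyl)hexa-1,5-dien-3-yl 3-methylbutanoate | C=CC[C@@H](OC(=O)CC(C)C)C(=C)CO[Si](C)(C)C(C)(C)C | intermediate
9 | 2-methylbut-2-ene | CC=C(C)C | starting material
10 | (3R)-2-({[tert-butyl(dimethyl)silyl]oxy}methyl)-6-methylhepta-1,5-dien-3-yl 3-methylbutanoate | CC(C)=CC[C@@H](OC(=O)CC(C)C)C(=C)CO[Si](C)(C)C(C)(C)C | intermediate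
11 | (3R)-2-(hydroxymethyl)-6-methylhepta-1,5-dien-3-yl 3-methylbutanoate | CC(C)=CC[C@@H](OC(=O)CC(C)C)C(=C)CO | intermediate
12 | (3R)-2-(bromomethyl)-6-methylhepta-1,5-dien-3-yl 3-methylbutanoate | CC(C)=CC[C@@H](OC(=O)CC(C)C)C(=C)CBr | intermediate
13 | 2,5-dimethoxybenzaldehyde | COc1ccc(OC)c(C=O)c1 | starting material
14 | bromomagnesium 1-(2,5-dimethoxyphenyl)prop-2-en-1-olate | C=CC(O[Mg]Br)c1cc(OC)ccc1OC | intermediate (not isolated)
15 | 1-(2,5-dimethoxyphenyl)prop-2-en-1-ol (racemic) | C=CC(O)c1cc(OC)ccc1OC | intermediate
16 | (3R)-2-({[1-(2,5-dimethoxyphenyl)prop-2-en-1-yl]oxy}methyl)-6-methylhepta-1,5-dien-3-yl 3-methylbutanoate (both epimers at the benzylic carbon) | CC(C)=CC[C@@H](OC(=O)CC(C)C)C(=C)COC(C=C)c1cc(OC)ccc1OC | intermediate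
17 | (1R)-1-[5-(2,5-dimethoxyphenyl)-2,5-dihydrofuran-3-yl]-4-methylpent-3-en-1-yl 3-methylbutanoate (both epimers at the aryl-bearing ring carbon) | CC(C)=CC[C@@H](OC(=O)CC(C)C)C1=CC(OC1)c1cc(OC)ccc1OC | intermediate
18 | (1R)-1-[5-(2,5-dimethoxyphenyl)furan-3-yl]-4-methylpent-3-en-1-yl 3-methylbutanoate | CC(C)=CC[C@@H](OC(=O)CC(C)C)c1coc(-c2cc(OC)ccc2OC)c1 | intermediate
19 | (1R)-1-[5-(3,6-dioxocyclohexa-1,4-dien-1-yl)furan-3-yl]-4-methylpent-3-en-1-yl 3-methylbutanoate | CC(C)=CC[C@@H](OC(=O)CC(C)C)c1coc(C2=CC(=O)C=CC2=O)c1 | target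

**Step count and risks**

Total step count: 12. Longest linear sequence: 11 steps (steps 1–7 and 9–12, from 1); step 8 is a one-step branch.

Steps most likely to fail:

1. Step 9. The heterogeneous alkylation of a hindered secondary alcohol may be sluggish, and silver-assisted ionisation of the bromide may be diverted into participation of the neighbouring ester carbonyl (acyl shift) or into elimination. Fallback, setting out from 6 and rejoining at 16: the ester is introduced only after the ether exists, so that an ordinary sodium-alkoxide Williamson etherification can be used. Alcohol 6 is silylated (TIPSOTf, 2,6-lutidine, CH2Cl2) to give (3R)-2-({[tert-butyl(dimethyl)silyl]oxy}methyl)-3-{[tri(propan-2-yl)silyl]oxy}hexa-1,5-diene F1. Cross-metathesis with 9 under the conditions of step 5 should give (3R)-2-({[tert-butyl(dimethyl)silyl]oxy}methyl)-6-methyl-3-{[tri(propan-2-yl)silyl]oxy}hepta-1,5-diene F2. HF·pyridine at 0 °C should remove only the primary silyl group to give (3R)-6-methyl-2-methylidene-3-{[tri(propan-2-yl)silyl]oxy}hept-5-en-1-ol F3, and CBr4/PPh3 should then give {[(3R)-2-(bromomethyl)-6-methylhepta-1,5-dien-3-yl]oxy}tri(propan-2-yl)silane F4. The sodium alkoxide of 15 (NaH, THF/DMF, 0 °C) should displace bromide to give {[(3R)-2-({[1-(2,5-dimethoxyphenyl)prop-2-en-1-yl]oxy}methyl)-6-methylhepta-1,5-dien-3-yl]oxy}tri(propan-2-yl)silane F5. Bu4NF in THF should free the secondary alcohol (3R)-2-({[1-(2,5-dimethoxyphenyl)prop-2-en-1-yl]oxy}methyl)-6-methylhepta-1,5-dien-3-ol F6, and acylation with 7 (pyridine, DMAP) then gives 16.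

2. Step 12. Oxidation of the electron-rich furan ring by tetravalent cerium may compete with demethylation of the arene. Fallback, setting out from 17 and rejoining at 19: the two oxidations are run in the opposite order so that tetravalent cerium never meets the furan. (NH4)2Ce(NO3)6 in MeCN/H2O at 0 °C should convert 17 into the quinone (1R)-1-[5-(3,6-dioxocyclohexa-1,4-dien-1-yl)-2,5-dihydrofuran-3-yl]-4-methylpent-3-en-1-yl 3-methylbutanoate F7, the cyclic benzylic ether being expected to survive as it does in oxidative demethylations of dimethoxyaryl cyclic ethers. Dehydrogenation of the dihydrofuran ring with DDQ (hydride taken from the ring CH2 next to oxygen, proton lost from the carbon next to the quinone) should then give 19.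

3. Step 6. The isovaleryl group may migrate from the secondary oxygen to the newly freed primary oxygen through a six-membered cyclic intermediate, during or after desilylation. Fallback, setting out from 10 and rejoining at 12: the free alcohol is never formed. Triphenylphosphine dibromide (Ph3PBr2, CH2Cl2, 0 °C to rt) is known to convert primary tert-butyldimethylsilyl ethers directly into bromides, so 10 should go to 12 in one operation; no compound outside the list arises (F0).

Further compounds

F1 | step 9 | (3R)-2-({[tert-butyl(dimethyl)silyl]oxy}methyl)-3-{[tri(propan-2-yl)silyl]oxy}hexa-1,5-diene | C=CC[C@@H](O[Si](C(C)C)(C(C)C)C(C)C)C(=C)CO[Si](C)(C)C(C)(C)C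
F2 | step 9 | (3R)-2-({[tert-butyl(dimethyl)silyl]oxy}methyl)-6-methyl-3-{[tri(propan-2-yl)silyl]oxy}hepta-1,5-diene | CC(C)=CC[C@@H](O[Si](C(C)C)(C(C)C)C(C)C)C(=C)CO[Si](C)(C)C(C)(C)C
F3 | step 9 | (3R)-6-methyl-2-methylidene-3-{[tri(propan-2-yl)silyl]oxy}hept-5-en-1-ol | CC(C)=CC[C@@H](O[Si](C(C)C)(C(C)C)C(C)C)C(=C)CO
F4 | step 9 | {[(3R)-2-(bromomethyl)-6-methylhepta-1,5-dien-3-yl]oxy}tri(propan-2-yl)silane | CC(C)=CC[C@@H](O[Si](C(C)C)(C(C)C)C(C)C)C(=C)CBr
F5 | step 9 | {[(3R)-2-({[1-(2,5-dimethoxyphenyl)prop-2-en-1-yl]oxy}methyl)-6-methylhepta-1,5-dien-3-yl]oxy}tri(propan-2-yl)silane | CC(C)=CC[C@@H](O[Si](C(C)C)(C(C)C)C(C)C)C(=C)COC(C=C)c1cc(OC)ccc1OC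
F6 | step 9 | (3R)-2-({[1-(2,5-dimethoxyphenyl)prop-2-en-1-yl]oxy}methyl)-6-methylhepta-1,5-dien-3-ol | CC(C)=CC[C@@H](O)C(=C)COC(C=C)c1cc(OC)ccc1OC
F7 | step 12 | (1R)-1-[5-(3,6-dioxocyclohexa-1,4-dien-1-yl)-2,5-dihydrofuran-3-yl]-4-methylpent-3-en-1-yl 3-methylbutanoate | CC(C)=CC[C@@H](OC(=O)CC(C)C)C1=CC(OC1)C1=CC(=O)C=CC1=O
F0 | step 6 | none | none
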